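**Strategy.** The catechol is disconnected at the C3–O bond of the benzoate ring, leading back to the (S)-20-methyldocosyl ester of salicylic acid whose C2 oxygen carries a di-tert-butylsilanol. Because C1 of the arene bears the ester, the only C–H ortho to the C2 oxygen is C3–H. A palladium-catalysed, silanol-directed oxygenation must therefore place the new oxygen there and, in the same operation, tie both oxygens into a five-membered 1,3,2-dioxasilole fused to the benzene ring. The precursor is assembled from a C5 chiral bromide, a C18 diacid, salicylic acid and di-tert-butylchlorosilane; buffered fluoride then releases the catechol.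

Key step: step 8

Remark: the commercial C5 bromide is assumed enantiopure. The coupling extends its CH2 group only, so the neighbouring stereocentre becomes C20 unchanged and keeps the (S) descriptor, and the C5 and C18 pieces give the 19 CH2 groups between the ester oxygen and C20.

Step 1
Reactants: 1 octadecanedioic acid
Product: 2 octadecane-1,18-diol
Conditions: LiAlH4, THF, 0 °C → reflux; then H2O, aq NaOH
Reagents that add atoms: none
Why: Exhaustive LiAlH4 reduction of both carboxylic acids to primary alcohols is routine for long-chain α,ω-diacids, and no other functional group is present.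

Step 2
Reactants: 2 octadecane-1,18-diol
Product: 3 18-bromooctadecan-1-ol
Conditions: 48% aq HBr (1.2 equiv), toluene, reflux
Reagents that add atoms: hydrogen bromide, Br
Why: Acid-mediated SN2 substitution of one hydroxyl in the two-phase HBr/toluene system should stop mainly at the monobromide, because the bromo alcohol passes into the toluene phase away from the acid, and residual diol and dibromide differ enough in polarity to be removed.

Step 3
Reactants: 3 18-bromooctadecan-1-ol
Product: 4 (18-bromooctadecyloxy)(tert-butyl)dimethylsilane
Conditions: TBSCl, imidazole, CH2Cl2/DMF, rt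
Reagents that add atoms: tert-butyldimethylsilyl chloride, CC(C)(C)[Si](C)(C)Cl
Why: Imidazole-promoted silyl ether formation at a primary alcohol removes the acidic proton that would otherwise consume the Grignard reagent of step 4.

Step 4
Reactants: 5 (S)-1-bromo-2-methylbutane; 4 (18-bromooctadecyloxy)(tert-butyl)dimethylsilane
Product: 8 (S)-20-methyldocosan-1-ol, via (S)-2-methylbutylmagnesium bromide 6 (not isolated), via (S)-20-methyldocosyl TBS ether 7 (not isolated)
Conditions: Mg, THF, 40 °C (5 → 6, 1.5 equiv); then 4, Li2CuCl4 (3 mol %), THF, −10 °C → rt; then HCl/MeOH, rt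
Reagents that add atoms: none
Why: Copper-catalysed alkyl–alkyl Grignard cross-coupling (Kumada-type, Li2CuCl4) joins the unhindered primary bromide to the primary Grignard reagent without touching the stereocentre, which sits one carbon away from magnesium and becomes C20 with the (S) configuration carried over from 5, and acidic methanol then cleaves the primary silyl ether in the same flask.

Step 5
Reactants: 8 (S)-20-methyldocosan-1-ol; 9 salicylic acid
Product: 10 (S)-20-methyldocosyl 2-hydroxybenzoate
Conditions: PPh3, DIAD, THF, 0 °C → rt
Reagents that add atoms: none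
Why: In this Mitsunobu esterification the carboxylic acid, far more acidic than the hydrogen-bonded phenol, is the pronucleophile that attacks the activated primary carbinol carbon, so the ester should form without phenol protection and without involving any stereocentre.

Step 6
Reactants: 10 (S)-20-methyldocosyl 2-hydroxybenzoate; 11 di-tert-butylchlorosilane
Product: 12 (S)-20-methyldocosyl 2-[(di-tert-butylsilyl)oxy]benzoate
Conditions: imidazole, DMAP (cat.), CH2Cl2/DMF, 40 °C
Reagents that add atoms: none
Why: Base-mediated O-silylation of the phenol succeeds with the hydridochlorosilane because Si–H makes it much less hindered than a di-tert-butyldihalosilane, and the alkyl ester is inert.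

Step 7
Reactants: 12 (S)-20-methyldocosyl 2-[(di-tert-butylsilyl)oxy]benzoate
Product: 14 (S)-20-methyldocosyl 2-{[di-tert-butyl(hydroxy)silyl]oxy}benzoate, via bromosilyl ether 13 (not isolated)
Conditions: NBS, CH2Cl2, 0 °C → rt; then H2O, NaHCO3, THF, rt
Reagents that add atoms: water, O
Why: Bromination of the Si–H bond by NBS followed by hydrolysis of the Si–Br bond (halogenation–hydrolysis of a hydrosilane) should give the silanol, which the two tert-butyl groups keep from condensing to a disiloxane.

Step 8
Reactants: 14 (S)-20-methyldocosyl 2-{[di-tert-butyl(hydroxy)silyl]oxy}benzoate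
Product: 17 (S)-20-methyldocosyl 2,2-di-tert-butylbenzo[d][1,3,2]dioxasilole-4-carboxylate, via C3 acetate 15 (not isolated), via silyl acetate 16 (not isolated)
Conditions: Pd(OPiv)2 (10 mol %), PhI(OAc)2 (2 equiv), PhMe, 100 °C
Reagents that add atoms: (diacetoxyiodo)benzene, CC(=O)OI(OC(C)=O)c1ccccc1
Why: The silanol binds divalent palladium and carboxylate-assisted palladation of C3–H, the only C–H ortho to the C2 oxygen, gives a six-membered palladacycle; PhI(OAc)2 oxidises it to tetravalent palladium and C–O reductive elimination forms the C3–O bond as the acetate 15. The silanol then takes over the acetyl group through a seven-membered transition state to give the silyl acetate 16, and the freed C3 phenol displaces acetate at silicon in a 5-exo-tet closure that forms the dioxasilole ring of 17 and masks the catechol against further oxidation. The closest known reaction type is the palladium-catalysed silanol-directed ortho C–H oxygenation of phenols to silylene-protected catechols with the same oxidant. No stereocentre is created, and neither C20 nor the saturated chain has a bond that these conditions can attack. The selectivity required is C3 over C6: the silanol on the C2 oxygen forms a strong, geometrically matched chelate, whereas the ester carbonyl is only a weak neutral donor, so palladation at C6 should not compete. The alkyl benzoate is a far poorer acyl donor than the aryl acetate, which should keep the silanol from attacking the C1 ester, and the raised catalyst loading answers the lower reactivity of the ester-deactivated ring.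

Step 9
Reactants: 17 (S)-20-methyldocosyl 2,2-di-tert-butylbenzo[d][1,3,2]dioxasilole-4-carboxylate
Product: 18 gentiside B, (S)-20-methyldocosyl 2,3-dihydroxybenzoate
Conditions: Bu4NF, AcOH, THF, 0 °C → rt, under argon
Reagents that add atoms: none
Why: Fluoride-mediated cleavage of the two aryl O–Si bonds (desilylation) is fast for a strained catechol silylene, and the acetic acid buffer keeps both the ester and the air-sensitive catechol away from basic conditions.

**Compound list**

1 | octadecanedioic acid | OC(=O)CCCCCCCCCCCCCCCCC(=O)O | starting material
2 | octadecane-1,18-diol | OCCCCCCCCCCCCCCCCCCO | intermediate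
3 | 18-bromooctadecan-1-ol | OCCCCCCCCCCCCCCCCCCBr | intermediate
4 | (18-bromooctadecyloxy)(tert-butyl)dimethylsilane | CC(C)(C)[Si](C)(C)OCCCCCCCCCCCCCCCCCCBr | intermediate
5 | (S)-1-bromo-2-methylbutane | CC[C@H](C)CBr | starting material
6 | (S)-2-methylbutylmagnesium bromide | CC[C@H](C)C[Mg]Br | intermediate (not isolated)
7 | tert-butyldimethyl{[(20S)-20-methyldocosyl]oxy}silane | CC[C@H](C)CCCCCCCCCCCCCCCCCCCO[Si](C)(C)C(C)(C)C | intermediate (not isolated)
8 | (S)-20-methyldocosan-1-ol | CC[C@H](C)CCCCCCCCCCCCCCCCCCCO | intermediate
9 | salicylic acid | OC(=O)c1ccccc1O | starting material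
10 | (S)-20-methyldocosyl 2-hydroxybenzoate | CC[C@H](C)CCCCCCCCCCCCCCCCCCCOC(=O)c1ccccc1O | intermediate
11 | di-tert-butylchlorosilane | CC(C)(C)[SiH](Cl)C(C)(C)C | starting material
12 | (S)-20-methyldocosyl 2-[(di-tert-butylsilyl)oxy]benzoate | CC[C@H](C)CCCCCCCCCCCCCCCCCCCOC(=O)c1ccccc1O[SiH](C(C)(C)C)C(C)(C)C | intermediate
13 | (S)-20-methyldocosyl 2-{[bromo(di-tert-butyl)silyl]oxy}benzoate | CC[C@H](C)CCCCCCCCCCCCCCCCCCCOC(=O)c1ccccc1O[Si](Br)(C(C)(C)C)C(C)(C)C | intermediate (not isolated)
14 | (S)-20-methyldocosyl 2-{[di-tert-butyl(hydroxy)silyl]oxy}benzoate | CC[C@H](C)CCCCCCCCCCCCCCCCCCCOC(=O)c1ccccc1O[Si](O)(C(C)(C)C)C(C)(C)C | intermediate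
15 | (S)-20-methyldocosyl 3-acetoxy-2-{[di-tert-butyl(hydroxy)silyl]oxy}benzoate | CC[C@H](C)CCCCCCCCCCCCCCCCCCCOC(=O)c1cccc(OC(C)=O)c1O[Si](O)(C(C)(C)C)C(C)(C)C | intermediate (not isolated)
16 | (S)-20-methyldocosyl 2-{[acetoxy(di-tert-butyl)silyl]oxy}-3-hydroxybenzoate | CC[C@H](C)CCCCCCCCCCCCCCCCCCCOC(=O)c1cccc(O)c1O[Si](OC(C)=O)(C(C)(C)C)C(C)(C)C | intermediate (not isolated)
17 | (S)-20-methyldocosyl 2,2-di-tert-butylbenzo[d][1,3,2]dioxasilole-4-carboxylate | CC[C@H](C)CCCCCCCCCCCCCCCCCCCOC(=O)c1cccc2O[Si](C(C)(C)C)(C(C)(C)C)Oc12 | intermediate
18 | gentiside B, (S)-20-methyldocosyl 2,3-dihydroxybenzoate | CC[C@H](C)CCCCCCCCCCCCCCCCCCCOC(=O)c1cccc(O)c1O | target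

**Step count.** Total: 9 steps. Longest linear sequence: 9 steps (1 → 18 through steps 1–9); 5, 9 and 11 enter as purchased materials.

**Steps most likely to fail**

1. Step 8. Palladation of the ester-deactivated ring may be slow. The directing group may be lost at 100 °C, either by protodesilylation or by acyl transfer to the C1 ester. The oxygenated arene may also degrade oxidatively before the silylene has closed. The fallback gives up C–H oxygenation and brings the catechol in preformed; it sets out from 8 and returns at 18. Carbodiimide esterification of 8 with commercial 2,3-bis(benzyloxy)benzoic acid (EDC·HCl, DMAP, CH2Cl2, rt) should give (S)-20-methyldocosyl 2,3-bis(benzyloxy)benzoate F1. Hydrogenolysis of both benzyl ethers (H2, Pd/C, EtOAc/THF, rt) then leads directly to 18; the saturated chain and the ester are inert to these conditions.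

2. Step 4. Homocoupling may occur during Grignard formation, the C18 bromide may be reduced or undergo elimination at copper, and incomplete conversion would leave bromo alcohol that is hard to separate from the product. The fallback forms the C18–C19 bond by sulfone carbanion alkylation; it sets out from 5 and 4 and returns at 7. Displacement of bromide in 5 by sulfinate (PhSO2Na, NaI cat., DMF, 80 °C) should give [(2S)-2-methylbutyl]sulfonylbenzene F2. Its α-lithio derivative (n-BuLi, THF/DMPU, −78 °C) is alkylated by the unhindered bromide 4 to give tert-butyldimethyl{[(20S)-20-methyl-19-(phenylsulfonyl)docosyl]oxy}silane F3 as both C19 epimers. The C20 stereocentre carries no acidic hydrogen and is not at risk. Reductive desulfonylation (sodium amalgam, Na2HPO4, MeOH/THF, −20 °C) removes the C19 stereocentre and gives 7, which is isolated here and converted into 8 by the acidic methanolysis of step 4.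

3. Step 7. Electrophilic bromination of the arene para to the silyloxy oxygen may compete with Si–H bromination, and the aryl O–Si bond may be cleaved while the hindered Si–Br bond is hydrolysed. The fallback installs silicon already at the silanol oxidation level; it sets out from 10 and returns at 14, bypassing 12 and 13. Treatment of 10 with tBu2Si(OTf)2 (1.1 equiv) and 2,6-lutidine in CH2Cl2 at 0 °C should give (S)-20-methyldocosyl 2-{[di-tert-butyl(trifluoromethylsulfonyloxy)silyl]oxy}benzoate F4, not isolated. Aqueous NaHCO3 hydrolyses its remaining Si–OTf bond to give 14.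

**Further compounds**

F1 | step 8 | (S)-20-methyldocosyl 2,3-bis(benzyloxy)benzoate | CC[C@H](C)CCCCCCCCCCCCCCCCCCCOC(=O)c1cccc(OCc2ccccc2)c1OCc1ccccc1
F2 | step 4 | [(2S)-2-methylbutyl]sulfonylbenzene | CC[C@H](C)CS(=O)(=O)c1ccccc1
F3 | step 4 | tert-butyldimethyl{[(20S)-20-methyl-19-(phenylsulfonyl)docosyl]oxy}silane, both C19 epimers | CC[C@H](C)C(S(=O)(=O)c1ccccc1)CCCCCCCCCCCCCCCCCCO[Si](C)(C)C(C)(C)C
F4 | step 7 | (S)-20-methyldocosyl 2-{[di-tert-butyl(trifluoromethylsulfonyloxy)silyl]oxy}benzoate | CC[C@H](C)CCCCCCCCCCCCCCCCCCCOC(=O)c1ccccc1O[Si](OS(=O)(=O)C(F)(F)F)(C(C)(C)C)C(C)(C)C
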